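**Plan**
1. Hardest feature: the strained 14-membered para/meta-cyclophane (ring B C1'–C4', ether O, ring A C3–C2–C1, both benzylic CH2, piperazine C2–C3–N4–C5). Second: the C8(guanine)–C5(ring A) bond ortho to a free phenol.
2. Retrosynthetic cuts, in order: guanine N7–C8 and N9–C8 (C8 becomes CHO); CHO–C5 of ring A (becomes C–H); ether bond O–C3 of ring A (becomes O–H + C–H); both piperazine CH2 back to lactam C=O; the two amide C–N bonds.
3. Enabling feature: without the O–C3 and C5–C8 bonds the target is (2S,5S)-2,5-bis(4-hydroxybenzyl)piperazine. It has a C2 axis through the piperazine ring, so the two phenol rings are homotopic and all four ortho C–H are equivalent. Every O-donor/C-acceptor pairing gives the same ether, and the cis arms lie on one face of the ring.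
4. Forward ring order: piperazinedione, then piperazine, then the 14-membered ring closed by a cytochrome P450 phenol-coupling enzyme on the unprotected, unfunctionalised bisphenol. The product has one phenol with one free ortho C–H; this is formylated and the guanine imidazole ring is annulated onto the formyl carbon.
5. Stereochemistry: both (S) centres come from L-tyrosine. No later step makes or breaks a bond at either centre.

Key step: step 3

Assumption: the guanine tautomers (7H as drawn, 9H) are treated as one compound, and the recombinant P450 with its redox partners (from synthetic genes) counts as a catalyst, not a starting material.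

Step 1
Reactants: 1 methyl L-tyrosinate (2 equiv)
Product: 3 cyclo(L-Tyr-L-Tyr) = (3S,6S)-3,6-bis(4-hydroxybenzyl)piperazine-2,5-dione, via dipeptide ester 2 (not isolated)
Conditions: neat melt, 140 °C, N2, MeOH distilled off; recrystallisation (aq. AcOH)
Reagents that add atoms: none
Why: Classical thermal cyclodimerisation of an α-amino ester: intermolecular aminolysis gives 2, whose cis-amide rotamer closes the six-membered ring by a second aminolysis; no bond to Cα is broken and no external base is present, so both (S) centres should be carried over, and recrystallisation should remove any trans isomer.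

Step 2
Reactants: 3 cyclo(L-Tyr-L-Tyr)
Product: 5 (2S,5S)-2,5-bis(4-hydroxybenzyl)piperazine, via bis(amine-borane) adduct 4 (not isolated)
Conditions: BH3·THF (excess), THF, reflux; MeOH; 6 M HCl, reflux; NaOH to pH 10
Reagents that add atoms: none
Why: Borane reduction of secondary lactams to amines is a standard way from piperazinediones to piperazines without epimerisation at Cα; the phenol O–H groups only consume hydride, and acid hydrolysis breaks adduct 4.

Step 3
Reactants: 5 (2S,5S)-2,5-bis(4-hydroxybenzyl)piperazine
Product: 7 piperazinomycin (2,5-bridged (2S,5S)-piperazine cyclophane; ring A 4-OH and 3-O-aryl), via dienone tautomer 6 (not isolated)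
Conditions: cytochrome P450 of the phenol-coupling class (recombinant, from an actinomycete piperazine-alkaloid gene cluster, cat.), ferredoxin, ferredoxin-NADP+ reductase, NADP+ (cat.), glucose dehydrogenase, D-glucose, air, KPi buffer pH 7.5, 30 °C
Reagents that add atoms: none
Why: The ferryl haem, formed from O2 and two electrons passed from NADPH through reductase and ferredoxin, abstracts the hydrogen atoms of the two phenol O–H groups in turn, and the enzyme-bound bis(phenoxyl) diradical recombines between the oxygen of one ring and an ortho carbon of the other to give dienone 6, which tautomerises to phenol 7 while O2 ends as water. The closest known reaction type is the P450-catalysed intramolecular aryl ether cross-link of tyrosine-type rings (glycopeptide cross-linking enzymes, cyclodityrosine-coupling CYPs), and bacterial pathways to this alkaloid family contain a P450 that accepts exactly this bisphenol. One ring is closed, the 14-membered cyclophane (para bridge over ring B, meta bridge over ring A), by O–C(ortho) radical recombination, with the strain paid for by the oxidant and by rearomatisation of 6. No stereocentre is created in 7, since the sp3 carbon of 6 disappears on tautomerisation, and C2/C5 are untouched; their cis relation lets both arms fold over one face of a boat-like piperazine. The step needs C–O rather than ortho,ortho C–C coupling, intra- rather than intermolecular coupling, and a stop after one coupling; the pocket holds the rings offset so that O faces C-ortho and isolates the radicals from other substrate molecules, and the alternative biaryl ring would be two atoms smaller and more strained. Regiochemistry is no issue, because the C2 axis of 5 makes both rings and all four ortho C–H positions equivalent.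

Step 4
Reactants: 7 piperazinomycin
Product: 9 N,N'-bis(trifluoroacetyl)piperazinomycin, via tris(trifluoroacetyl) derivative 8 (not isolated)
Conditions: (CF3CO)2O, pyridine, CH2Cl2, 0 °C to rt; then MeOH, rt
Reagents that add atoms: trifluoroacetic anhydride O=C(OC(=O)C(F)(F)F)C(F)(F)F
Why: Standard N-acylation gives trifluoroacetamides that are stable to the hot CF3CO2H of step 5 and labile to ammonia; the phenol is acylated too (8), but the aryl trifluoroacetate is methanolysed selectively in the quench.

Step 5
Reactants: 9 N,N'-bis(trifluoroacetyl)piperazinomycin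
Product: 11 5-formyl-N,N'-bis(trifluoroacetyl)piperazinomycin (CHO on ring A ortho to OH), via aldimine 10 (not isolated)
Conditions: hexamethylenetetramine, CF3CO2H, 80 °C; then H2O, 50 °C
Reagents that add atoms: hexamethylenetetramine C1N2CN3CN1CN(C2)C3; water O
Why: Duff formylation: the iminium ion from protonated hexamine attacks ortho to the hydrogen-bonding phenol O–H, a hydride shift gives aldimine 10 and water hydrolyses it; ring A has one free position ortho to OH (C3 bears the ether, C1 the CH2), ring B is only an aryl ether and much less nucleophilic, and 2-alkoxy-4-alkylphenols are known substrates.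

Step 6
Reactants: 11 5-formyl-N,N'-bis(trifluoroacetyl)piperazinomycin; 12 2,5,6-triaminopyrimidin-4(3H)-one sulfate
Product: 15 N,N'-bis(trifluoroacetyl)guanipiperazine A, via Schiff base 13 (not isolated), via dihydropurine aminal 14 (not isolated)
Conditions: (a) NaOAc, DMSO–H2O, N2, 60 °C; (b) FeCl3 (cat.), O2 (1 atm), 90 °C
Reagents that add atoms: none
Why: Oxidative aldehyde variant of the Traube purine synthesis: the 5-NH2 group, the only amine of 12 not tied up in an amidine or vinylogous amide, condenses to Schiff base 13, the 6-NH2 adds to the C=N bond to give aminal 14, and O2 dehydrogenates it to the aromatic imidazole ring, as known for 8-arylxanthines and 8-arylguanines.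

Step 7
Reactants: 15 N,N'-bis(trifluoroacetyl)guanipiperazine A
Product: 16 guanipiperazine A
Conditions: NH3 (7 M in MeOH), 40 °C, sealed vessel, N2; evaporation
Reagents that add atoms: none
Why: Ammonolysis is a standard cleavage of trifluoroacetamides; it should free both piperazine N–H groups without affecting the diaryl ether, the guanine lactam or the two stereocentres, and should leave the neutral free base after evaporation.

**Compound list**
1 | methyl L-tyrosinate | COC(=O)[C@@H](N)Cc1ccc(O)cc1 | starting material
2 | methyl L-tyrosyl-L-tyrosinate | N[C@@H](Cc1ccc(O)cc1)C(=O)N[C@@H](Cc1ccc(O)cc1)C(=O)OC | intermediate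
3 | cyclo(L-Tyr-L-Tyr), (3S,6S)-3,6-bis(4-hydroxybenzyl)piperazine-2,5-dione | O=C1N[C@@H](Cc2ccc(O)cc2)C(=O)N[C@H]1Cc1ccc(O)cc1 | intermediate
4 | bis(amine-borane) adduct of 5 (configuration at N undefined) | Oc1ccc(cc1)C[C@H]1C[NH+]([BH3-])[C@H](C[NH+]1[BH3-])Cc1ccc(O)cc1 | intermediate
5 | (2S,5S)-2,5-bis(4-hydroxybenzyl)piperazine | Oc1ccc(cc1)C[C@H]1CN[C@H](CN1)Cc1ccc(O)cc1 | intermediate
6 | 6-aryloxycyclohexa-2,4-dienone tautomer of 7 (transient sp3 carbon undefined) | O=C1C=CC2=CC1Oc1ccc(cc1)C[C@H]1CN[C@H](CN1)C2 | intermediate
7 | piperazinomycin | Oc1ccc2cc1Oc1ccc(cc1)C[C@H]1CN[C@H](CN1)C2 | intermediate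
8 | O,N,N'-tris(trifluoroacetyl)piperazinomycin | FC(F)(F)C(=O)Oc1ccc2cc1Oc1ccc(cc1)C[C@H]1CN(C(=O)C(F)(F)F)[C@H](CN1C(=O)C(F)(F)F)C2 | intermediate
9 | N,N'-bis(trifluoroacetyl)piperazinomycin | Oc1ccc2cc1Oc1ccc(cc1)C[C@H]1CN(C(=O)C(F)(F)F)[C@H](CN1C(=O)C(F)(F)F)C2 | intermediate
10 | ring A C5 aldimine of 9 | N=Cc1cc2cc(c1O)Oc1ccc(cc1)C[C@H]1CN(C(=O)C(F)(F)F)[C@H](CN1C(=O)C(F)(F)F)C2 | intermediate
11 | 5-formyl-N,N'-bis(trifluoroacetyl)piperazinomycin | O=Cc1cc2cc(c1O)Oc1ccc(cc1)C[C@H]1CN(C(=O)C(F)(F)F)[C@H](CN1C(=O)C(F)(F)F)C2 | intermediate
12 | 2,5,6-triaminopyrimidin-4(3H)-one sulfate | Nc1nc(N)c(N)c(=O)[nH]1.OS(=O)(=O)O | starting material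
13 | (E)-Schiff base of 11 with the 5-NH2 group of 12 | Nc1nc(N)c(/N=C/c2cc3cc(c2O)Oc2ccc(cc2)C[C@H]2CN(C(=O)C(F)(F)F)[C@H](CN2C(=O)C(F)(F)F)C3)c(=O)[nH]1 | intermediate
14 | 8-aryl-7,8-dihydroguanine aminal (C8 undefined) | Nc1nc2NC(c3cc4cc(c3O)Oc3ccc(cc3)C[C@H]3CN(C(=O)C(F)(F)F)[C@H](CN3C(=O)C(F)(F)F)C4)Nc2c(=O)[nH]1 | intermediate
15 | N,N'-bis(trifluoroacetyl)guanipiperazine A | Nc1nc2nc(-c3cc4cc(c3O)Oc3ccc(cc3)C[C@H]3CN(C(=O)C(F)(F)F)[C@H](CN3C(=O)C(F)(F)F)C4)[nH]c2c(=O)[nH]1 | intermediate
16 | guanipiperazine A | Nc1nc2nc(-c3cc4cc(c3O)Oc3ccc(cc3)C[C@H]3CN[C@H](CN3)C4)[nH]c2c(=O)[nH]1 | target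

Total step count: 7. Longest linear sequence: 7 (1 to 16; 12 is bought).

**Steps most likely to fail**

Step 3. Conversion may stall because O2 reduction uncouples from substrate oxidation or because electron transfer from a non-native redox pair is slow. Phenoxyl radicals may also escape into solution and oligomerise. The fallback sets out from 5 and returns at 9, using the classical oxidative coupling of 2,6-dihalophenols, which keeps the C2 logic. Selective N-acylation with ethyl trifluoroacetate and Et3N in MeOH would give the bis(trifluoroacetamide) F1. Exhaustive ortho-bromination (NBS, 4 equiv) would give the still C2-symmetric tetrabromide F2. Thallium(III) nitrate in MeOH–THF at high dilution would make one phenol oxygen attack a bromine-bearing ortho carbon of the other ring and give the bromodienone F3. Zinc in acetic acid would reduce it to the tribromo diaryl ether F4, and hydrogenolysis (H2, Pd/C, NaOAc) would remove the three bromines to give 9.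

Step 5. Electrophilic substitution may be sluggish because the neighbouring aryloxy group shields the phenol. Forcing conditions may bring attack on ring B or acid-induced degradation of the strained ether. The fallback sets out from 9 and returns at 11, and delivers the carbon under neutral conditions through a boron tether. Phenylboronic acid, paraformaldehyde and catalytic propionic acid in refluxing toluene (ortho-specific templated hydroxymethylation) would give the 2-phenyl-1,3,2-benzodioxaborin F5. Transesterification with pinacol would release the ortho-hydroxymethylphenol F6, and MnO2 in CH2Cl2 would oxidise the benzylic alcohol to 11.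

Step 6. The electron-rich triaminopyrimidinone may be oxidised by air before it condenses. The sequence may stall at the hydrogen-bonded salicylaldimine, or the phenol ring may be over-oxidised. The fallback sets out from 11 and returns at 16 by the non-oxidative acylative Traube route. Chlorite oxidation with sulfamic acid as hypochlorite scavenger would give the salicylic acid F7. Coupling with 12 (EDC, HOBt, i-Pr2NEt, DMF) at the 5-NH2 group would give the 5-acylaminopyrimidinone F8. Heating in 1 M aqueous NaOH under N2 followed by neutralisation would close the imidazole ring by dehydration and cleave both trifluoroacetamides in the same operation, giving 16.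

**Further compounds**
F1 | step 3 | (2S,5S)-2,5-bis(4-hydroxybenzyl)-1,4-bis(trifluoroacetyl)piperazine | Oc1ccc(cc1)C[C@H]1CN(C(=O)C(F)(F)F)[C@H](CN1C(=O)C(F)(F)F)Cc1ccc(O)cc1
F2 | step 3 | (2S,5S)-2,5-bis(3,5-dibromo-4-hydroxybenzyl)-1,4-bis(trifluoroacetyl)piperazine | Oc1c(Br)cc(cc1Br)C[C@H]1CN(C(=O)C(F)(F)F)[C@H](CN1C(=O)C(F)(F)F)Cc1cc(Br)c(O)c(Br)c1
F3 | step 3 | macrocyclic 2,6-dibromo-6-aryloxycyclohexa-2,4-dienone (sp3 C–Br carbon undefined) | O=C1C(Br)=CC2=CC1(Br)Oc1c(Br)cc(cc1Br)C[C@H]1CN(C(=O)C(F)(F)F)[C@H](CN1C(=O)C(F)(F)F)C2
F4 | step 3 | 5,3',5'-tribromo-N,N'-bis(trifluoroacetyl)piperazinomycin | Oc1c(Br)cc2cc1Oc1c(Br)cc(cc1Br)C[C@H]1CN(C(=O)C(F)(F)F)[C@H](CN1C(=O)C(F)(F)F)C2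
F5 | step 5 | 2-phenyl-4H-1,3,2-benzodioxaborin fused to ring A of 9 | c1ccccc1B1OCc2cc3cc(c2O1)Oc1ccc(cc1)C[C@H]1CN(C(=O)C(F)(F)F)[C@H](CN1C(=O)C(F)(F)F)C3
F6 | step 5 | 5-hydroxymethyl-N,N'-bis(trifluoroacetyl)piperazinomycin | OCc1cc2cc(c1O)Oc1ccc(cc1)C[C@H]1CN(C(=O)C(F)(F)F)[C@H](CN1C(=O)C(F)(F)F)C2
F7 | step 6 | 5-carboxy-N,N'-bis(trifluoroacetyl)piperazinomycin | OC(=O)c1cc2cc(c1O)Oc1ccc(cc1)C[C@H]1CN(C(=O)C(F)(F)F)[C@H](CN1C(=O)C(F)(F)F)C2
F8 | step 6 | N-(2,6-diamino-4-oxo-3,4-dihydropyrimidin-5-yl)amide of F7 | Nc1nc(N)c(NC(=O)c2cc3cc(c2O)Oc2ccc(cc2)C[C@H]2CN(C(=O)C(F)(F)F)[C@H](CN2C(=O)C(F)(F)F)C3)c(=O)[nH]1
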